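# Proposed synthesis of (+)-miliusane XVII (17) through a 2-methoxyfuran Diels–Alder adduct

Atom labels follow the spiro numbering of the target: C1 (lactone CH–O), O2, C3 (lactone C=O), C4 (CH2), C5 (spiro carbon), C6 (ring C=O), C7=C8, C9 (CH–OAc), C10 (CH2). The side chain on C1 is C1'H=C2'(CH3)–C3'H2–C4'H=C5'H–C6'(CH3)2OH.

## The problem

Compound 17 is a 2-oxaspiro[4.5]decane in which a γ-lactone (C1, O2, C3, C4, C5) and a cyclohex-2-enone (C5 to C10) share the quaternary carbon C5. C5 lies between the ring ketone C6 and the lactone carbinol C1, so it must be built as a fully substituted carbon with two oxygenated carbon branches.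

There are three stereocentres: C5 (R), C9 (S) and C1 (R). C5 and C9 are 1,3-related across the carbocycle, with the C9 oxygen cis to the C5–C1 bond, so both can be fixed if the ring closes in one stereospecific event. C1 lies outside the carbocycle; its alkenyl group points to the C6 side of the lactone and its hydrogen to the C10 side, and this must be relayed from C5 or imposed by a reagent.

The side chain is a (1'E,4'E) skipped diene with a trisubstituted alkene and a tertiary allylic alcohol terminus. Several groups are fragile:
- the 4-acetoxy enone is sensitive to base and to nucleophiles;
- the skipped diene moves into conjugation under base or metal hydrides;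
- the tertiary allylic alcohol ionises in acid;
- the C1–O bond is allylic.

The enabling feature is the array C6(=O)–C7=C8–C9(–O). C6 and C9 are 1,4-related and both carry oxygen, as do the two α-carbons of a 2-alkoxyfuran joined by the ring oxygen, and C7=C8 is the furan double bond that survives. C5–C10 is then a two-carbon dienophile, and because C5 bears C1 and C4 but no hydrogen, it is an α-methylene lactone type acceptor whose oxygen-bridged adduct cannot aromatise.

## Retrosynthesis

**Side-chain terminus (17 ⇒ 15 + 16).** The C4'=C5' alkene is cut by cross-metathesis, leading to acetate 15 with a plain allyl terminus and 2-methylbut-3-en-2-ol (16). Against carrying the whole chain from the start, this keeps the acid-labile tertiary allylic alcohol out of every earlier step and shortens the side-chain building block to five carbons. The forward reaction must be E-selective and must leave the trisubstituted alkene and the ring enone alone.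

**Acetate and enone (15 ⇒ 14 ⇒ 13).** The acetate is traced to alcohol 14. The hydroxy enone of 14 is then closed in the retrosynthetic sense to the bridged methyl ketal 13, in which the C9 oxygen is tied to C6. The ketal hides the enone from the organolithium, hydride and oxidant used earlier and carries the C9 configuration. The forward step is a mild aqueous acid hydrolysis that breaks only the C6–O bonds.

**Lactone carbonyl (13 ⇒ 10).** The O2–C3(=O) unit is traced to the 1,4-diol 10, with C3 as a primary alcohol and C1 as a secondary allylic alcohol. This is needed because the lactone of 17 has its carbonyl remote from C5, whereas a dienophile needs its activating carbonyl on C5. The lactone is therefore "turned round": the carbonyl carbon of the cycloadduct becomes C1 and its OCH2 becomes C3. The forward step must oxidise the primary alcohol selectively in the presence of the hindered secondary one.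

**C1 and the side chain (10 ⇒ 9 ⇒ 3 + 6).** The C1–H bond is cut to give enone 9. The C1–C1' bond is then cut to give lactone 3 and alkenyllithium 7, made from iodide 6. Compared with adding the alkenyl metal to an aldehyde at C1, the ketone route puts C1 under control of a chiral reducing agent rather than of the substrate alone. It asks for a single addition to a lactone carbonyl that has no α-hydrogen, and for a 1,2-selective, face-selective reduction.

**Carbocycle (3 ⇒ 1 + 2).** The bonds C5–C6 and C9–C10 are cut together, giving 2-methoxyfuran (1) and α-methylene-γ-butyrolactone (2), both purchased. No other cut removes the ring, the quaternary centre, C9 and the whole oxidation pattern at once. The forward cycloaddition needs ortho regiochemistry, an exo lactone carbonyl and one enantiotopic face.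

**Iodide (6 ⇒ 4).** The C2'–CH3 and C1'–I bonds are traced to pent-1-en-4-yne (4) by syn carboalumination and iodinolysis, which fixes the E geometry in one operation.

## Roads not taken

**Alternative 1:** The cut is made inside the carbocycle by removing C7, so the precursor is the spiro cyclopentanone A2, which already holds C1, C5, C9 and the side-chain diene. Forward, Me3SiCHN2 under Sc(OTf)3 catalysis adds to the C6 carbonyl and the C8 methylene migrates, giving cyclohexanone A1.
- Merits: the stereocentres are set in a compact spiro[4.4] system, only known reaction types are used, and later desaturation can only go toward C7 because C5 has no hydrogen.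
- Weak points: A2 is a β-silyloxy ketone that can eliminate under Lewis acid; migration of C8 must beat that of quaternary C5, and a second insertion is possible. A1 still needs the C7=C8 double bond, an exchange of the group on the C9 oxygen and the metathesis. Above all, A2, with a quaternary spiro centre and two further stereocentres, is no easier to make than the target carbocycle.
- Comparison: on stereochemical risk this road is safer than the chosen plan. The chosen plan sets against it one cycloaddition of purchased compounds that delivers ring, C5, C9 and the latent enone pattern, with a racemic variant plus resolution in reserve.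

**Alternative 2:** The C5–C10 bond is cut and the C6 ketone traced to a tertiary carbinol, giving epoxy alcohol A4: a symmetric cyclopent-3-enol attached to C5 of a C5–C1 epoxide. Forward, a Lewis acid opens the epoxide at C5 while a ring methylene migrates anti, giving the ring-enlarged β-hydroxy ketone A3.
- Merits: the step is stereospecific, and C5 and C1 both come from one epoxide. This is better than the chosen plan, where C1 needs a separate reduction.
- Weak points: the epoxide may open at the propargylic C1, the ester may capture the developing cation at C5, and enantioselective epoxidation of this trisubstituted alkene beside a tertiary alcohol is uncertain. A3 has its alkene at C8=C9 and no oxygen on C9. It therefore still needs an enone transposition with stereoselective C9 oxygenation, lactonisation, and a regio- and stereoselective hydrometalation/allylation of the propynyl group.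
- Comparison: the chosen plan answers the advantage at C1 with a reagent-controlled reduction and obtains the C9 oxygen and the enone position from the cycloaddition itself.

**Alternative 3:** The C5–C1 bond is cut. The precursor is the prochiral bis(arylacetate) acylal A6 of the complete side-chain enal. Forward, zerovalent palladium ionises one carboxylate and the tethered phenol attacks C1 through its ipso carbon, giving the spiro lactone 2,4-cyclohexadienone A5 with loss of aromaticity.
- Merits: this is the most convergent road; lactone, quaternary centre, C1 and the finished side chain arrive in one catalytic asymmetric step. If it worked it would be shorter than the chosen plan.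
- Weak points: O-allylation and attack at other ring positions compete with ipso attack; two stereocentres must be controlled at once; 6,6-disubstituted 2,4-cyclohexadienones such as A5 dimerise readily. C9 is still an sp2 enol ether carbon, so hydrolysis and a regio- and face-selective reduction of the C9 carbonyl beside the C6 ketone and the lactone would follow.
- Comparison: the chosen plan is longer by a few steps but fixes C9 together with C5 in the cycloaddition and never passes through a free dienone.

Key step: step 1

Assumption: the sense of induction of the oxazaborolidinium catalyst with an α-methylene lactone, which lacks the α-hydrogen of the usual ester models, cannot be derived with confidence; the catalyst enantiomer that delivers 3 is fixed from the configuration of the first adduct, and the route is written for it.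

## Route

Step 1
Reactants: 1 2-methoxyfuran; 2 α-methylene-γ-butyrolactone
Product: 3 exo cycloadduct (1S,2R,4S)-1-methoxy-7-oxaspiro[bicyclo[2.2.1]hept-5-ene-2,3'-oxolan]-2'-one (lactone carbonyl syn to the oxygen bridge)
Conditions: B-(o-tolyl)oxazaborolidine from α,α-diphenylprolinol (20 mol %; enantiomer chosen for the (1S,2R,4S) adduct), HNTf2 (18 mol %), 1 (2 equiv), CH2Cl2, −78 °C; Et3N, −78 °C
Reagents that add atoms: none
Why: Proposed new method: the boron cation binds the lactone carbonyl of 2 and lowers the LUMO of the exocyclic alkene, so that 1 should add in a concerted but strongly asynchronous [4+2] cycloaddition; the closest known reaction types are the oxazaborolidinium-catalysed Diels–Alder reaction of furan with acrylates and the uncatalysed cycloaddition of 2-alkoxyfurans with acrylate-type dienophiles. The unsubstituted α-carbon of 1, which has the largest HOMO coefficient, bonds first to the methylene carbon (C9–C10), and the methoxy-bearing carbon then closes onto the lactone α-carbon (C6–C5); this ortho orientation is secured by the methoxy donor. The six-membered carbocycle C5–C6–C7–C8–C9–C10 is closed by suprafacial union of diene and dienophile and appears as the carbon ring of a 7-oxabicyclo[2.2.1]heptene. C6 and C9 are tied to each other by the oxygen bridge, and C5 is set relative to them by the exo transition state, in which the carbonyl lies syn to the bridge and the lactone CH2 takes the endo position, the usual preference of s-cis-locked α-substituted acceptors. The absolute configuration depends on which face of the bound dienophile the aryl groups of the catalyst leave open. Quaternary C5 rules out aromatisation, and the cold amine quench keeps the Lewis acid from ionising the bridged ketal.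

Step 2
Reactants: 4 pent-1-en-4-yne
Product: 6 (1E)-1-iodo-2-methylpenta-1,4-diene, via alkenyl(dimethyl)alane 5 (not isolated)
Conditions: Me3Al (2 equiv), Cp2ZrCl2 (0.2 equiv), CH2Cl2, 0 °C → rt; then I2, THF, −30 → 0 °C
Reagents that add atoms: trimethylaluminium, C[Al](C)C; iodine, II
Why: Negishi zirconium-catalysed carboalumination adds methyl and aluminium syn across the alkyne with aluminium on the terminal carbon, and iodinolysis with retention gives the E iodide. The monosubstituted alkene does not react under these conditions.

Step 3
Reactants: 6 (1E)-1-iodo-2-methylpenta-1,4-diene; 3 exo cycloadduct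
Product: 9 hydroxy enone (2E)-1-[(1S,2S,4S)-2-(2-hydroxyethyl)-1-methoxy-7-oxabicyclo[2.2.1]hept-5-en-2-yl]-3-methylhexa-2,5-dien-1-one (acyl group exo), via alkenyllithium 7 (not isolated), via lithium hemiketal alkoxide 8 (not isolated)
Conditions: 6 (1.3 equiv), t-BuLi (2.6 equiv), Et2O, −78 °C; then 3, −78 °C; AcOH/THF, −78 °C
Reagents that add atoms: none
Why: Iodine–lithium exchange gives 7 with retention of alkene geometry, and acyl substitution at the lactone carbonyl, which has no α-hydrogen, should stop at the tetrahedral alkoxide 8 at −78 °C, so the ketone is released only in the cold acid quench when no organolithium is left. The cold quench also keeps the skipped diene out of conjugation; the bridged ketal and the strained ring alkene should be inert to 7 at this temperature.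

Step 4
Reactants: 9 hydroxy enone
Product: 10 diol (1R,2E)-1-[(1S,2S,4S)-2-(2-hydroxyethyl)-1-methoxy-7-oxabicyclo[2.2.1]hept-5-en-2-yl]-3-methylhexa-2,5-dien-1-ol
Conditions: (S)-2-methyl-CBS-oxazaborolidine (0.5 equiv), catecholborane (3 equiv), toluene, −78 °C; MeOH, then aq. NaOH
Reagents that add atoms: none
Why: Corey–Bakshi–Shibata reduction, 1,2-selective for enones: boron should bind the carbonyl lone pair remote from quaternary C5 (the large group) and deliver hydride to the face that gives the (1R) carbinol, the sense in which this catalyst turns acetophenone into (R)-1-phenylethanol. In the unchelated rotamer with C=O eclipsing C5–C4 this is also the open face (toward C10; the other is covered by the methoxy bridgehead), whereas a chelating hydride would hold the carbonyl toward the methoxy oxygen and expose the opposite face, hence the non-chelating conditions. Catecholborane at −78 °C should leave the alkenes untouched.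

Step 5
Reactants: 10 diol
Product: 13 bridged-ketal spirolactone (1S,2R,4S,2'R)-1-methoxy-2'-[(1E)-2-methylpenta-1,4-dien-1-yl]-7-oxaspiro[bicyclo[2.2.1]hept-5-ene-2,3'-oxolan]-5'-one, via hydroxy aldehyde 11 (not isolated), via lactol 12 (not isolated)
Conditions: TEMPO (0.2 equiv), PhI(OAc)2 (2.5 equiv), NaHCO3, CH2Cl2, 0 °C → rt
Reagents that add atoms: none
Why: TEMPO/PhI(OAc)2 oxidative lactonisation of a 1,4-diol: the oxoammonium ion should oxidise the unhindered primary alcohol much faster than the neopentyl secondary one, aldehyde 11 closes with the C1 hydroxyl to lactol 12, and 12 is oxidised on to the lactone. No bond to C1 is broken, so its configuration is kept; NaHCO3 takes up the acetic acid and protects the ketal.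

Step 6
Reactants: 13 bridged-ketal spirolactone
Product: 14 (1R,5R,9S)-9-hydroxy-1-[(1E)-2-methylpenta-1,4-dien-1-yl]-2-oxaspiro[4.5]dec-7-ene-3,6-dione
Conditions: 0.1 M aq. HCl, THF, 0 °C
Reagents that add atoms: water, O
Why: Acid-catalysed ketal hydrolysis: protonation of the bridging oxygen and cleavage of its bond to C6, assisted by the methoxy lone pair, gives a conjugated oxocarbenium ion that water converts into the C6 ketone with loss of methanol and relief of ring strain. The C9–O bond is not broken, so the hydroxyl stays cis to C1, and quaternary C5 rules out aromatisation.

Step 7
Reactants: 14 hydroxy enone lactone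
Product: 15 (1R,5R,9S)-1-[(1E)-2-methylpenta-1,4-dien-1-yl]-3,6-dioxo-2-oxaspiro[4.5]dec-7-en-9-yl acetate
Conditions: Ac2O, pyridine, DMAP (cat.), CH2Cl2, 0 °C
Reagents that add atoms: acetic anhydride, CC(=O)OC(C)=O
Why: Standard DMAP-catalysed acetylation of the only hydroxyl group; the short reaction at 0 °C should avoid elimination from the 4-acetoxy enone.

Step 8
Reactants: 15 acetate; 16 2-methylbut-3-en-2-ol
Product: 17 (+)-miliusane XVII
Conditions: 16 (10 equiv), second-generation Hoveyda–Grubbs catalyst (5 mol %), 1,4-benzoquinone (10 mol %), CH2Cl2, 40 °C
Reagents that add atoms: none
Why: Olefin cross-metathesis between the monosubstituted alkene of 15 and the hindered tertiary allylic alcohol 16, which homodimerises slowly and is used in excess; the bulky carbinol end should enforce the E alkene. The trisubstituted alkene and the ring enone should not take part, and benzoquinone suppresses migration of the skipped diene.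

## Compound list

1 | 2-methoxyfuran | COc1ccco1 | starting material
2 | α-methylene-γ-butyrolactone (3-methylideneoxolan-2-one) | C=C1CCOC1=O | starting material
3 | exo cycloadduct, (1S,2R,4S)-1-methoxy-7-oxaspiro[bicyclo[2.2.1]hept-5-ene-2,3'-oxolan]-2'-one, lactone carbonyl syn to the oxygen bridge | CO[C@@]12C=C[C@@H](O1)C[C@@]23C(=O)OCC3 | intermediate
4 | pent-1-en-4-yne | C=CCC#C | starting material
5 | dimethyl[(1E)-2-methylpenta-1,4-dien-1-yl]alane, formed in situ | C[Al](C)/C=C(\C)CC=C | intermediate
6 | (1E)-1-iodo-2-methylpenta-1,4-diene | I/C=C(\C)CC=C | intermediate
7 | [(1E)-2-methylpenta-1,4-dien-1-yl]lithium, formed in situ | [Li]/C=C(\C)CC=C | intermediate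
8 | lithium alkoxide of the cyclic hemiketal from 7 and 3 (tetrahedral adduct at C1, configuration at C1 not defined), formed in situ | CO[C@@]12C=C[C@@H](O1)C[C@]23CCOC3(O[Li])/C=C(\C)CC=C | intermediate
9 | hydroxy enone, (2E)-1-[(1S,2S,4S)-2-(2-hydroxyethyl)-1-methoxy-7-oxabicyclo[2.2.1]hept-5-en-2-yl]-3-methylhexa-2,5-dien-1-one, acyl group exo | CO[C@@]12C=C[C@@H](O1)C[C@@]2(CCO)C(=O)/C=C(\C)CC=C | intermediate
10 | diol, (1R,2E)-1-[(1S,2S,4S)-2-(2-hydroxyethyl)-1-methoxy-7-oxabicyclo[2.2.1]hept-5-en-2-yl]-3-methylhexa-2,5-dien-1-ol | CO[C@@]12C=C[C@@H](O1)C[C@@]2(CCO)[C@H](O)/C=C(\C)CC=C | intermediate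
11 | hydroxy aldehyde, the C3 aldehyde of diol 10 with the (1R) carbinol unchanged, formed in situ | CO[C@@]12C=C[C@@H](O1)C[C@@]2(CC=O)[C@H](O)/C=C(\C)CC=C | intermediate
12 | lactol, five-membered cyclic hemiacetal of 11 (mixture at the hemiacetal carbon C3), formed in situ | CO[C@@]12C=C[C@@H](O1)C[C@]23CC(O)O[C@@H]3/C=C(\C)CC=C | intermediate
13 | bridged-ketal spirolactone, (1S,2R,4S,2'R)-1-methoxy-2'-[(1E)-2-methylpenta-1,4-dien-1-yl]-7-oxaspiro[bicyclo[2.2.1]hept-5-ene-2,3'-oxolan]-5'-one (target numbering: C1 R, C5 R, C6 S, C9 S) | CO[C@@]12C=C[C@@H](O1)C[C@]23CC(=O)O[C@@H]3/C=C(\C)CC=C | intermediate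
14 | (1R,5R,9S)-9-hydroxy-1-[(1E)-2-methylpenta-1,4-dien-1-yl]-2-oxaspiro[4.5]dec-7-ene-3,6-dione | O[C@@H]1C=CC(=O)[C@@]2(CC(=O)O[C@@H]2/C=C(\C)CC=C)C1 | intermediate
15 | (1R,5R,9S)-1-[(1E)-2-methylpenta-1,4-dien-1-yl]-3,6-dioxo-2-oxaspiro[4.5]dec-7-en-9-yl acetate | CC(=O)O[C@@H]1C=CC(=O)[C@@]2(CC(=O)O[C@@H]2/C=C(\C)CC=C)C1 | intermediate
16 | 2-methylbut-3-en-2-ol | CC(C)(O)C=C | starting material
17 | (+)-miliusane XVII, (1R,5R,9S)-1-[(1E,4E)-6-hydroxy-2,6-dimethylhepta-1,4-dien-1-yl]-3,6-dioxo-2-oxaspiro[4.5]dec-7-en-9-yl acetate | CC(=O)O[C@@H]1C=CC(=O)[C@@]2(CC(=O)O[C@@H]2/C=C(\C)C/C=C/C(C)(C)O)C1 | target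

## Step count and least certain steps

Total step count: 8. Longest linear sequence: 7 steps (steps 1, 3, 4, 5, 6, 7, 8 from 1 and 2); step 2 is a one-step side branch.

**Step 1 (key step, proposed new method).** Three processes could defeat it:
- the asynchronous transition state may leak into conjugate addition at the free furan α-position instead of closing the second bond onto the quaternary carbon;
- the cationic Lewis acid may degrade the electron-rich furan or ionise the bridged ketal of the product;
- facial discrimination may be poor because the lactone lacks the α-hydrogen contact of the ester models.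

The fallback sets out from 1 and 2 and gives up asymmetric catalysis. The two are combined without a catalyst, neat or under high pressure, as known for 2-alkoxyfurans and acrylate-type dienophiles. This gives the racemic exo adduct, that is 3 together with its mirror-image exo cycloadduct F1. Preparative chromatography on a chiral stationary phase separates the two, and the route is rejoined at 3.

**Step 4.** Facial selectivity may be poor or inverted. This would happen if the ketone reacts through a rotamer whose open face is the exo face, or if the catalyst reads the alkenyl group rather than C5 as the large substituent. The antipodal catalyst is the first remedy. The fallback changes the order of events and sets out from 3. Reduction with i-Bu2AlH in CH2Cl2 at −78 °C gives the lactol F2. The alkenylmagnesium reagent made from 7 and MgBr2·OEt2 (3 equiv) is then added. In a six-membered magnesium chelate between the aldehyde oxygen and the methoxy oxygen the exo face is open; alkenyl attack there places hydrogen and alkenyl group as required, the reverse of what hydride attack on the same face of the ketone would give. This leads directly to 10, bypassing 9.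

**Step 3.** Over-addition may occur if the tetrahedral alkoxide collapses before the quench, conversion at the hindered carbonyl may be incomplete, and the doubly allylic position may be metalated. The fallback sets out from 3 and runs in four operations:
- MeNH(OMe)·HCl and i-PrMgCl in THF at −20 °C open the lactone to the hydroxy Weinreb amide F3;
- immediate silylation with TESCl and imidazole gives the triethylsilyl ether F4;
- addition of 7 at −78 °C, which cannot over-add, gives the silyl-protected enone F5;
- TBAF buffered with AcOH in THF at 0 °C removes the silyl group.

The route is rejoined at 9.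

**Step 5.** The secondary allylic alcohol may be oxidised in competition with the primary one, and the acetic acid released may open the ketal if buffering is insufficient. The fallback sets out from 9, so C3 is oxidised before C1 is a carbinol:
- TEMPO (cat.), NaClO2 and NaOCl (cat.) in MeCN with pH 6.7 phosphate buffer give the keto acid F6;
- TMSCHN2 in toluene/MeOH gives the keto methyl ester F7;
- reduction as in step 4 gives the hydroxy ester F8.

F8 should close to the lactone with loss of methanol on standing or gentle warming with a trace of Et3N, rejoining the route at 13.

## Further compounds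

F1 | step 1 | mirror-image exo cycloadduct (enantiomer of 3) | CO[C@]12C=C[C@H](O1)C[C@]23C(=O)OCC3
F2 | step 4 | lactol from reduction of the lactone carbonyl of 3 (mixture at the hemiacetal carbon) | CO[C@@]12C=C[C@@H](O1)C[C@@]23C(O)OCC3
F3 | step 3 | hydroxy Weinreb amide, N-methoxy-N-methyl amide at C1 with free 2-hydroxyethyl chain on C5 | CO[C@@]12C=C[C@@H](O1)C[C@@]2(CCO)C(=O)N(C)OC
F4 | step 3 | triethylsilyl ether of F3 | CO[C@@]12C=C[C@@H](O1)C[C@@]2(CCO[Si](CC)(CC)CC)C(=O)N(C)OC
F5 | step 3 | triethylsilyl ether of hydroxy enone 9 | CO[C@@]12C=C[C@@H](O1)C[C@@]2(CCO[Si](CC)(CC)CC)C(=O)/C=C(\C)CC=C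
F6 | step 5 | keto acid, C3 carboxylic acid of enone 9 | CO[C@@]12C=C[C@@H](O1)C[C@@]2(CC(=O)O)C(=O)/C=C(\C)CC=C
F7 | step 5 | keto methyl ester of F6 | CO[C@@]12C=C[C@@H](O1)C[C@@]2(CC(=O)OC)C(=O)/C=C(\C)CC=C
F8 | step 5 | hydroxy methyl ester with the (1R) carbinol | CO[C@@]12C=C[C@@H](O1)C[C@@]2(CC(=O)OC)[C@H](O)/C=C(\C)CC=C
A1 | alternative 1 | ring-expanded spiro lactone cyclohexanone, C9 tert-butyldimethylsilyl ether, C1, C5 and C9 arranged as in the target | CC(C)(C)[Si](C)(C)O[C@@H]1CCC(=O)[C@@]2(CC(=O)O[C@@H]2/C=C(\C)CC=C)C1
A2 | alternative 1 | spiro cyclopentanone precursor of A1 (lacks C7) | CC(C)(C)[Si](C)(C)O[C@@H]1CC(=O)[C@@]2(CC(=O)O[C@@H]2/C=C(\C)CC=C)C1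
A3 | alternative 2 | 2,2-disubstituted cyclohex-4-enone with the C1 propargylic carbinol and the methyl acetate arm | COC(=O)C[C@@]1([C@H](O)C#CC)CC=CCC1=O
A4 | alternative 2 | epoxy alcohol precursor of A3, 1-hydroxycyclopent-3-enyl group on C5 of the C5–C1 epoxide | COC(=O)C[C@@]1(C2(O)CC=CC2)O[C@@H]1C#CC
A5 | alternative 3 | spiro lactone 2,4-cyclohexadienone with C9 as methyl enol ether | COC1C=CC(=O)[C@@]2(CC(=O)O[C@@H]2/C=C(\C)C/C=C/C(C)(C)O)C=1
A6 | alternative 3 | prochiral allylic acylal, bis(2-hydroxy-5-methoxyphenylacetate) of the side-chain enal | COc1ccc(O)c(CC(=O)OC(OC(=O)Cc2cc(OC)ccc2O)/C=C(\C)C/C=C/C(C)(C)O)c1
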